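**Plan**

1. Retrosynthetic cuts, in order: the O‑acetyl group; the lactone C–O bond and the lactone C3–C4 bond (glyoxylate aldol); the bond from lactone C4 to the CH(CH2OAc) carbon (Claisen, which also creates the exo‑methylene); the side‑chain C=C (aldol/elimination); both carbocycles at the ring‑fusion bond C3a–C7a together with C4–C5 (intramolecular Diels–Alder); then the open chain (Johnson–Claisen, cross‑metathesis, alkynylation, Wittig).
2. Forward order: a linear triene ester is assembled in six steps, one cycloaddition closes the six‑ and the five‑membered ring, the activating formyl group is reduced to the second C4 methyl, and the side chain is grown outward, with the lactone closed in the penultimate step and the acetate added last.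
3. Enabling feature (hydrindane numbered as octahydro‑1H‑indene: C1 bears the side chain, C3a–H and C7a–CH3 are the fusion atoms, C4 is CMe2): the six‑membered ring C3a–C4–C5–C6–C7–C7a is a diene (C7a=C7–C6=C5, with the 7a‑methyl as its Z substituent) plus a dienophile (C3a=C4). C1–C2–C3 of the five‑membered ring is a three‑carbon tether. Because C4 is CMe2, one methyl can be carried as the activating CHO.
4. Stereochemistry: C1 comes from a catalytic asymmetric alkynylation relayed by a chair Johnson–Claisen. C3a and C7a come from the cycloaddition (endo mode, control by the allylic C1 centre). The CH(CH2OAc) centre comes from A(1,3)‑controlled face selection in the Claisen step. The two lactone centres come from a prolinol‑catalysed anti aldol.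

Key step: step 7

Assumption: in steps 2 and 14 the catalyst enantiomer named is the one expected to give the configuration drawn; if the sense of induction is the opposite, its commercial mirror image is used.

Step 1
Reactants: 1 pent-4-enal; 2 2-(triphenyl-λ5-phosphanylidene)propanal
Product: 3 (2E)-2-methylhepta-2,6-dienal
Conditions: PhMe, 80 °C
Reagents that add atoms: none
Why: Wittig olefination; the formyl‑stabilised ylide reacts with the aliphatic aldehyde much faster than with the enal product and should give the E trisubstituted alkene (no stereocentre is formed).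

Step 2
Reactants: 3 (2E)-2-methylhepta-2,6-dienal; 4 ethynyl(trimethyl)silane
Product: 5 (3S,4E)-4-methyl-1-(trimethylsilyl)nona-4,8-dien-1-yn-3-ol
Conditions: 4 (3 equiv), Me2Zn (3 equiv), (R,R)-ProPhenol (10 mol %), Ph3P=O (20 mol %), PhMe, 0 °C → rt; aq. NH4Cl
Reagents that add atoms: none
Why: Zinc/ProPhenol‑catalysed enantioselective 1,2‑addition of an alkynylzinc to an enal (asymmetric alkynylation); the dinuclear zinc catalyst differentiates the aldehyde faces and sets the S carbinol centre, whose chirality is later relayed to C1 of the hydrindane.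

Step 3
Reactants: 5 (3S,4E)-4-methyl-1-(trimethylsilyl)nona-4,8-dien-1-yn-3-ol; 6 1,1,1-triethoxyethane
Product: 8 ethyl (3R,4E)-3-(but-3-en-1-yl)-4-methyl-7-(trimethylsilyl)hept-4-en-6-ynoate, via ketene acetal 7 (not isolated)
Conditions: 6 (6 equiv), EtCO2H (cat.), 140 °C, EtOH distilled off
Reagents that add atoms: none
Why: Johnson–Claisen (orthoester Claisen) rearrangement through ketene acetal 7; in the chair transition state the alkynyl group sits equatorial, so the carbinol chirality is transferred suprafacially to the new C3 centre (R) and the new trisubstituted alkene is E, while the silyl‑capped propargylic arm is expected to react more slowly than the allylic arm.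

Step 4
Reactants: 8 ethyl (3R,4E)-3-(but-3-en-1-yl)-4-methyl-7-(trimethylsilyl)hept-4-en-6-ynoate; 9 2-methylprop-2-enal
Product: 10 ethyl (3R,4E)-4-methyl-3-[(3E)-4-methyl-5-oxopent-3-en-1-yl]-7-(trimethylsilyl)hept-4-en-6-ynoate
Conditions: 9 (8 equiv), second-generation Hoveyda–Grubbs catalyst [RuCl2(=CH-C6H4-2-O-i-Pr)(H2IMes)] (5 mol %), CH2Cl2, 40 °C
Reagents that add atoms: none
Why: Olefin cross‑metathesis of the only monosubstituted alkene with methacrolein, which should give the E enal; the trisubstituted enyne alkene and the silyl‑capped alkyne are expected to be too hindered to engage the ruthenium carbene.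

Step 5
Reactants: 10 ethyl (3R,4E)-4-methyl-3-[(3E)-4-methyl-5-oxopent-3-en-1-yl]-7-(trimethylsilyl)hept-4-en-6-ynoate
Product: 11 ethyl (3R,4E)-4-methyl-3-[(3E)-4-methyl-5-oxopent-3-en-1-yl]hept-4-en-6-ynoate
Conditions: K2CO3 (0.2 equiv), EtOH, 0 °C → rt
Reagents that add atoms: none
Why: Base‑catalysed protodesilylation of the alkynylsilane; ethanol as solvent avoids transesterification of the ethyl ester and no stereocentre is touched.

Step 6
Reactants: 11 ethyl (3R,4E)-4-methyl-3-[(3E)-4-methyl-5-oxopent-3-en-1-yl]hept-4-en-6-ynoate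
Product: 12 ethyl (3R,4E)-4-methyl-3-[(3E)-4-methyl-5-oxopent-3-en-1-yl]hepta-4,6-dienoate
Conditions: H2 (1 atm), Pd/CaCO3 poisoned with Pb(OAc)2 (Lindlar catalyst), quinoline, EtOAc, rt
Reagents that add atoms: none
Why: Lindlar semi‑hydrogenation of the terminal alkyne to a vinyl group completes the (E)-1,3‑diene; the conjugated trisubstituted enal alkene should not be reduced over poisoned palladium.

Step 7
Reactants: 12 ethyl (3R,4E)-4-methyl-3-[(3E)-4-methyl-5-oxopent-3-en-1-yl]hepta-4,6-dienoate
Product: 13 ethyl 2-[(1R,3aR,4R,7aS)-4-formyl-4,7a-dimethyl-2,3,3a,4,5,7a-hexahydro-1H-inden-1-yl]acetate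
Conditions: Me2AlCl (1.5 equiv), CH2Cl2, −78 → −20 °C; 1 M HCl
Reagents that add atoms: none
Why: Me2AlCl binds the formyl group and the (E)-2-methyl enal adds across the diene, whose tethered terminus carries the Z methyl, in a concerted, asynchronous intramolecular [4+2] cycloaddition (type 1 intramolecular Diels–Alder reaction of a terminally activated 1,3,8‑nonatriene). The closest known reaction type is the Lewis‑acid‑promoted intramolecular Diels–Alder synthesis of angularly methylated trans‑hydrindanes from trienes that carry a Z methyl group on the tethered diene carbon. The cyclohexene ring closes by the cycloaddition itself through the new bonds C3a–C7a and C4–C5, and the cyclopentane ring closes at the same moment as the fused ring spanned by the three‑carbon tether when the ring‑fusion bond C3a–C7a forms. C7a is set by the allylic centre C1, whose CH2CO2Et arm lies anti to the approaching dienophile while its hydrogen takes the inside position eclipsing the diene, so that the arm ends cis to the angular methyl; C3a is set by the endo orientation of the aluminium‑bound formyl group, which with the E enal places the tether exo and gives the trans ring fusion; C4 follows from suprafacial addition (CHO cis to H‑3a) and loses its chirality in step 9. The step needs endo over exo selectivity and diene π‑facial selectivity (regiochemistry is fixed by the tether), and these should be secured by the E geometries of both partners, by Lewis‑acid activation at low temperature and by the pre‑set C1 centre.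

Step 8
Reactants: 13 ethyl 2-[(1R,3aR,4R,7aS)-4-formyl-4,7a-dimethyl-2,3,3a,4,5,7a-hexahydro-1H-inden-1-yl]acetate
Product: 14 ethyl 2-[(1R,3aR,4R,7aS)-4-(1,3-dithiolan-2-yl)-4,7a-dimethyl-2,3,3a,4,5,7a-hexahydro-1H-inden-1-yl]acetate
Conditions: HSCH2CH2SH, BF3·OEt2 (0.2 equiv), CH2Cl2, 0 °C
Reagents that add atoms: ethane-1,2-dithiol, SCCS
Why: Lewis‑acid‑catalysed dithioacetalisation of the neopentyl aldehyde; the ester and the alkene are inert and no stereocentre changes.

Step 9
Reactants: 14 ethyl 2-[(1R,3aR,4R,7aS)-4-(1,3-dithiolan-2-yl)-4,7a-dimethyl-2,3,3a,4,5,7a-hexahydro-1H-inden-1-yl]acetate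
Product: 15 ethyl 2-[(1R,3aS,7aR)-4,4,7a-trimethyloctahydro-1H-inden-1-yl]acetate
Conditions: Raney Ni (W-2, excess), H2 (1 atm), EtOH, reflux
Reagents that add atoms: none
Why: Raney‑nickel desulfurisation (Mozingo reduction) turns the former activating formyl group into the second C4 methyl, and the same nickel/H2 system should hydrogenate the cis‑disubstituted ring alkene; C4 becomes achiral and the other centres are untouched.

Step 10
Reactants: 15 ethyl 2-[(1R,3aS,7aR)-4,4,7a-trimethyloctahydro-1H-inden-1-yl]acetate; 16 2-{[tert-butyl(dimethyl)silyl]oxy}acetaldehyde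
Product: 17 ethyl 4-{[tert-butyl(dimethyl)silyl]oxy}-3-hydroxy-2-[(1R,3aS,7aR)-4,4,7a-trimethyloctahydro-1H-inden-1-yl]butanoate (epimers at C2 and C3)
Conditions: LDA, THF, −78 °C; then 16; aq. NH4Cl
Reagents that add atoms: none
Why: Lithium ester‑enolate aldol addition; the two new centres form unselectively, which is harmless because both become sp2 carbons in step 11.

Step 11
Reactants: 17 ethyl 4-{[tert-butyl(dimethyl)silyl]oxy}-3-hydroxy-2-[(1R,3aS,7aR)-4,4,7a-trimethyloctahydro-1H-inden-1-yl]butanoate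
Product: 19 ethyl (2E)-4-{[tert-butyl(dimethyl)silyl]oxy}-2-[(1S,3aS,7aS)-4,4,7a-trimethyloctahydro-1H-inden-1-yl]but-2-enoate, via mesylate 18 (not isolated)
Conditions: MsCl, Et3N, CH2Cl2, 0 °C; then DBU, rt
Reagents that add atoms: none
Why: Mesylation and E1cB elimination; the conjugated ester should form as the E isomer (ester trans to CH2OSi), which avoids A(1,3) strain between the ester and the CH2OSi group.

Step 12
Reactants: 19 ethyl (2E)-4-{[tert-butyl(dimethyl)silyl]oxy}-2-[(1S,3aS,7aS)-4,4,7a-trimethyloctahydro-1H-inden-1-yl]but-2-enoate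
Product: 20 (2E)-4-{[tert-butyl(dimethyl)silyl]oxy}-2-[(1S,3aS,7aS)-4,4,7a-trimethyloctahydro-1H-inden-1-yl]but-2-en-1-ol
Conditions: i-Bu2AlH (2.5 equiv), CH2Cl2, −78 → 0 °C; aq. potassium sodium tartrate
Reagents that add atoms: none
Why: 1,2‑Reduction of the conjugated ester with i-Bu2AlH gives the allylic alcohol with retention of alkene geometry; the silyl ether is stable.

Step 13
Reactants: 20 (2E)-4-{[tert-butyl(dimethyl)silyl]oxy}-2-[(1S,3aS,7aS)-4,4,7a-trimethyloctahydro-1H-inden-1-yl]but-2-en-1-ol; 21 ethoxyethene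
Product: 23 (3R)-3-({[tert-butyl(dimethyl)silyl]oxy}methyl)-4-[(1R,3aS,7aS)-4,4,7a-trimethyloctahydro-1H-inden-1-yl]pent-4-enal, via allyl vinyl ether 22 (not isolated)
Conditions: 21 (solvent), Hg(OAc)2 (0.2 equiv), reflux; evaporate; xylene, 150 °C (sealed tube)
Reagents that add atoms: none
Why: Mercury‑catalysed vinyl ether exchange followed by Claisen rearrangement of allyl vinyl ether 22; because CH2OSi is cis to the hydrindane, A(1,3) strain holds H‑1 in the alkene plane and the chair transition state should form on the face anti to the quaternary C7a, which sets the new centre as R and creates the 1,1‑disubstituted alkene.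

Step 14
Reactants: 23 (3R)-3-({[tert-butyl(dimethyl)silyl]oxy}methyl)-4-[(1R,3aS,7aS)-4,4,7a-trimethyloctahydro-1H-inden-1-yl]pent-4-enal; 24 ethyl 2-oxoacetate
Product: 25 ethyl (2R,3S,4R)-4-({[tert-butyl(dimethyl)silyl]oxy}methyl)-3-formyl-2-hydroxy-5-[(1R,3aS,7aS)-4,4,7a-trimethyloctahydro-1H-inden-1-yl]hex-5-enoate
Conditions: 24 (polymer form in PhMe, 3 equiv), (S)-α,α-bis[3,5-bis(trifluoromethyl)phenyl]prolinol (10 mol %), MeCN, H2O (3 equiv), rt
Reagents that add atoms: none
Why: Enamine‑mediated (prolinol‑catalysed) cross‑aldol reaction of an aldehyde donor with ethyl glyoxylate; the catalyst fixes the E enamine and its reacting face, and the hydrogen‑bonded glyoxylate should give the anti adduct (2R,3S) under catalyst control over the neighbouring C4 centre.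

Step 15
Reactants: 25 ethyl (2R,3S,4R)-4-({[tert-butyl(dimethyl)silyl]oxy}methyl)-3-formyl-2-hydroxy-5-[(1R,3aS,7aS)-4,4,7a-trimethyloctahydro-1H-inden-1-yl]hex-5-enoate
Product: 28 (3R,4R)-3-hydroxy-4-[(2R)-1-hydroxy-3-[(1R,3aS,7aS)-4,4,7a-trimethyloctahydro-1H-inden-1-yl]but-3-en-2-yl]oxolan-2-one, via diol ester 26 (not isolated), via silyl lactone 27 (not isolated)
Conditions: NaBH4, EtOH, −20 °C; then 2 M aq. HCl, THF, rt
Reagents that add atoms: none
Why: Chemoselective borohydride reduction of the aldehyde, then acid‑promoted 5‑exo‑trig lactonisation onto the ethyl ester and hydrolysis of the primary silyl ether; the anti aldol relationship becomes the cis 3‑hydroxy‑4‑alkyl lactone and no stereocentre is touched.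

Step 16
Reactants: 28 (3R,4R)-3-hydroxy-4-[(2R)-1-hydroxy-3-[(1R,3aS,7aS)-4,4,7a-trimethyloctahydro-1H-inden-1-yl]but-3-en-2-yl]oxolan-2-one
Product: 29 (2R)-2-[(3R,4R)-4-hydroxy-5-oxooxolan-3-yl]-3-[(1R,3aS,7aS)-4,4,7a-trimethyloctahydro-1H-inden-1-yl]but-3-en-1-yl acetate
Conditions: AcCl (1.1 equiv), 2,4,6-collidine, CH2Cl2, −78 °C
Reagents that add atoms: acetyl chloride, CC(=O)Cl
Why: Selective O‑acetylation of the primary alcohol with acetyl chloride and a hindered pyridine base at low temperature; the secondary hydroxyl next to the lactone carbonyl is more hindered and less nucleophilic and should remain free.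

**Compound list**

1 | pent-4-enal | C=CCCC=O | starting material
2 | 2-(triphenyl-λ5-phosphanylidene)propanal | CC(C=O)=P(c1ccccc1)(c1ccccc1)c1ccccc1 | starting material
3 | (2E)-2-methylhepta-2,6-dienal | C=CCC/C=C(C)/C=O | intermediate
4 | ethynyl(trimethyl)silane | C#C[Si](C)(C)C | starting material
5 | (3S,4E)-4-methyl-1-(trimethylsilyl)nona-4,8-dien-1-yn-3-ol | C=CCC/C=C(C)/[C@H](O)C#C[Si](C)(C)C | intermediate
6 | 1,1,1-triethoxyethane | CC(OCC)(OCC)OCC | starting material
7 | (3S,4E)-3-[(1-ethoxyethenyl)oxy]-4-methyl-1-(trimethylsilyl)nona-4,8-dien-1-yne (ketene acetal) | C=CCC/C=C(C)/[C@H](OC(=C)OCC)C#C[Si](C)(C)C | intermediate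
8 | ethyl (3R,4E)-3-(but-3-en-1-yl)-4-methyl-7-(trimethylsilyl)hept-4-en-6-ynoate | CCOC(=O)C[C@@H](CCC=C)/C(C)=C/C#C[Si](C)(C)C | intermediate
9 | 2-methylprop-2-enal | C=C(C)C=O | starting material
10 | ethyl (3R,4E)-4-methyl-3-[(3E)-4-methyl-5-oxopent-3-en-1-yl]-7-(trimethylsilyl)hept-4-en-6-ynoate | CCOC(=O)C[C@@H](CC/C=C(C)/C=O)/C(C)=C/C#C[Si](C)(C)C | intermediate
11 | ethyl (3R,4E)-4-methyl-3-[(3E)-4-methyl-5-oxopent-3-en-1-yl]hept-4-en-6-ynoate | CCOC(=O)C[C@@H](CC/C=C(C)/C=O)/C(C)=C/C#C | intermediate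
12 | ethyl (3R,4E)-4-methyl-3-[(3E)-4-methyl-5-oxopent-3-en-1-yl]hepta-4,6-dienoate | CCOC(=O)C[C@@H](CC/C=C(C)/C=O)/C(C)=C/C=C | intermediate
13 | ethyl 2-[(1R,3aR,4R,7aS)-4-formyl-4,7a-dimethyl-2,3,3a,4,5,7a-hexahydro-1H-inden-1-yl]acetate | CCOC(=O)C[C@H]1CC[C@H]2[C@](C)(C=O)CC=C[C@]12C | intermediate
14 | ethyl 2-[(1R,3aR,4R,7aS)-4-(1,3-dithiolan-2-yl)-4,7a-dimethyl-2,3,3a,4,5,7a-hexahydro-1H-inden-1-yl]acetate | CCOC(=O)C[C@H]1CC[C@H]2[C@](C)(C3SCCS3)CC=C[C@]12C | intermediate
15 | ethyl 2-[(1R,3aS,7aR)-4,4,7a-trimethyloctahydro-1H-inden-1-yl]acetate | CCOC(=O)C[C@H]1CC[C@H]2C(C)(C)CCC[C@]12C | intermediate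
16 | 2-{[tert-butyl(dimethyl)silyl]oxy}acetaldehyde | O=CCO[Si](C)(C)C(C)(C)C | starting material
17 | ethyl 4-{[tert-butyl(dimethyl)silyl]oxy}-3-hydroxy-2-[(1R,3aS,7aR)-4,4,7a-trimethyloctahydro-1H-inden-1-yl]butanoate (epimers at C2 and C3) | CCOC(=O)C(C(O)CO[Si](C)(C)C(C)(C)C)[C@H]1CC[C@H]2C(C)(C)CCC[C@]12C | intermediate
18 | ethyl 4-{[tert-butyl(dimethyl)silyl]oxy}-3-[(methanesulfonyl)oxy]-2-[(1R,3aS,7aR)-4,4,7a-trimethyloctahydro-1H-inden-1-yl]butanoate (mesylate) | CCOC(=O)C(C(OS(C)(=O)=O)CO[Si](C)(C)C(C)(C)C)[C@H]1CC[C@H]2C(C)(C)CCC[C@]12C | intermediate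
19 | ethyl (2E)-4-{[tert-butyl(dimethyl)silyl]oxy}-2-[(1S,3aS,7aS)-4,4,7a-trimethyloctahydro-1H-inden-1-yl]but-2-enoate | CCOC(=O)/C(=C/CO[Si](C)(C)C(C)(C)C)[C@H]1CC[C@H]2C(C)(C)CCC[C@]12C | intermediate
20 | (2E)-4-{[tert-butyl(dimethyl)silyl]oxy}-2-[(1S,3aS,7aS)-4,4,7a-trimethyloctahydro-1H-inden-1-yl]but-2-en-1-ol | OC/C(=C/CO[Si](C)(C)C(C)(C)C)[C@H]1CC[C@H]2C(C)(C)CCC[C@]12C | intermediate
21 | ethoxyethene | C=COCC | starting material
22 | tert-butyl{[(2E)-4-(ethenyloxy)-3-[(1S,3aS,7aS)-4,4,7a-trimethyloctahydro-1H-inden-1-yl]but-2-en-1-yl]oxy}dimethylsilane (allyl vinyl ether) | C=COC/C(=C/CO[Si](C)(C)C(C)(C)C)[C@H]1CC[C@H]2C(C)(C)CCC[C@]12C | intermediate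
23 | (3R)-3-({[tert-butyl(dimethyl)silyl]oxy}methyl)-4-[(1R,3aS,7aS)-4,4,7a-trimethyloctahydro-1H-inden-1-yl]pent-4-enal | O=CC[C@@H](CO[Si](C)(C)C(C)(C)C)C(=C)[C@H]1CC[C@H]2C(C)(C)CCC[C@]12C | intermediate
24 | ethyl 2-oxoacetate | CCOC(=O)C=O | starting material
25 | ethyl (2R,3S,4R)-4-({[tert-butyl(dimethyl)silyl]oxy}methyl)-3-formyl-2-hydroxy-5-[(1R,3aS,7aS)-4,4,7a-trimethyloctahydro-1H-inden-1-yl]hex-5-enoate | C=C([C@H]1CC[C@H]2C(C)(C)CCC[C@]12C)[C@H](CO[Si](C)(C)C(C)(C)C)[C@H](C=O)[C@@H](O)C(=O)OCC | intermediate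
26 | ethyl (2R,3R,4R)-4-({[tert-butyl(dimethyl)silyl]oxy}methyl)-2-hydroxy-3-(hydroxymethyl)-5-[(1R,3aS,7aS)-4,4,7a-trimethyloctahydro-1H-inden-1-yl]hex-5-enoate (diol ester) | C=C([C@H]1CC[C@H]2C(C)(C)CCC[C@]12C)[C@H](CO[Si](C)(C)C(C)(C)C)[C@H](CO)[C@@H](O)C(=O)OCC | intermediate
27 | (3R,4R)-4-[(2R)-1-{[tert-butyl(dimethyl)silyl]oxy}-3-[(1R,3aS,7aS)-4,4,7a-trimethyloctahydro-1H-inden-1-yl]but-3-en-2-yl]-3-hydroxyoxolan-2-one (silyl lactone) | C=C([C@H]1CC[C@H]2C(C)(C)CCC[C@]12C)[C@H](CO[Si](C)(C)C(C)(C)C)[C@@H]1COC(=O)[C@@H]1O | intermediate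
28 | (3R,4R)-3-hydroxy-4-[(2R)-1-hydroxy-3-[(1R,3aS,7aS)-4,4,7a-trimethyloctahydro-1H-inden-1-yl]but-3-en-2-yl]oxolan-2-one | C=C([C@H]1CC[C@H]2C(C)(C)CCC[C@]12C)[C@H](CO)[C@@H]1COC(=O)[C@@H]1O | intermediate
29 | (2R)-2-[(3R,4R)-4-hydroxy-5-oxooxolan-3-yl]-3-[(1R,3aS,7aS)-4,4,7a-trimethyloctahydro-1H-inden-1-yl]but-3-en-1-yl acetate | C=C([C@H]1CC[C@H]2C(C)(C)CCC[C@]12C)[C@H](COC(C)=O)[C@@H]1COC(=O)[C@@H]1O | target

**Step count and risks**

Total step count: 16. Longest linear sequence: 16 steps (from pent-4-enal 1; all other inputs are commercial reagents).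

The three steps most likely to fail:

Step 7. The cycloaddition may lose endo or π‑facial control, giving the cis‑fused or the C1‑epimeric hydrindene, or the Lewis acid may oligomerise the alkyl‑substituted diene before it cyclises. The fallback changes the activation from a Lewis‑acid‑bound aldehyde to a cationic dienophile. It sets out from 12, which is acetalised with ethane-1,2-diol (PPTS, benzene, reflux with water removal) to the dioxolane triene F1. A catalytic amount of CF3SO3H in CH2Cl2 at −78 °C should then open the acetal to an alkoxy‑substituted allyl cation, which undergoes a stepwise ionic Diels–Alder reaction at low temperature and recloses to the dioxolane adduct F2. Treatment of F2 with ethane-1,2-dithiol and BF3·OEt2 exchanges the acetal directly for the dithiolane, and the fallback comes back to the route at 14.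

Step 13. The sigmatropic shift may discriminate poorly between the two faces of the allyl unit, so that the epimer at the CH(CH2OSi) carbon forms, or the vinyl transfer to the hindered alcohol may stay incomplete. The fallback replaces substrate control by chiral‑pool control and sets out from 20. Esterification with 2-[(4R)-2,2-dimethyl-5-oxo-1,3-dioxolan-4-yl]acetic acid (CC1(C)O[C@H](CC(=O)O)C(=O)O1; DCC, DMAP, CH2Cl2) gives the dioxolanone ester F3. Ethanolysis of the dioxolanone (EtOH, cat. K2CO3, 0 °C) gives the hydroxy diester F4. A dianionic Ireland–Claisen rearrangement (LDA, 2.2 equiv, THF, −78 °C; Me3SiCl; warm to rt; mild acid work‑up) should then give the pentenoic acid F5. In this step the lithium alkoxide chelates the ester enolate, fixing its geometry and the face that bonds (anti to the ethoxycarbonyl group), and the chair transition state with the E allyl unit sets the neighbouring centre, so all three side‑chain centres derive from the malate carbon. Reduction of the acid through its mixed anhydride (i-BuOCOCl, N-methylmorpholine, THF, −15 °C; then NaBH4, H2O) gives diol ester 26, where the fallback comes back to the route; the acid treatment of step 15 follows.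

Step 4. The ruthenium carbene may be sequestered by the silyl enyne (enyne metathesis), or the terminal alkene may homodimerise. The fallback avoids metathesis by installing both enal termini at the outset. It sets out from 2: hydrolysis of 2,5-dimethoxytetrahydrofuran (COC1CCC(OC)O1; dilute aq. HCl) gives butanedial F6, and a double Wittig reaction with 2 (2.1 equiv, PhMe, 80 °C) gives the symmetric dienedial F7. Mono‑alkynylation with 4 under the conditions of step 2, with F7 in threefold excess and recovered, gives the hydroxy enynal F8. Johnson–Claisen rearrangement with 6 under the conditions of step 3, followed by an acidic work‑up that returns any acetalised aldehyde, comes back to the route at 10.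

**Further compounds**

F1 | step 7 | ethyl (3R,4E)-3-[(3E)-4-(1,3-dioxolan-2-yl)pent-3-en-1-yl]-4-methylhepta-4,6-dienoate | CCOC(=O)C[C@@H](CC/C=C(C)/C1OCCO1)/C(C)=C/C=C
F2 | step 7 | ethyl 2-[(1R,3aR,4R,7aS)-4-(1,3-dioxolan-2-yl)-4,7a-dimethyl-2,3,3a,4,5,7a-hexahydro-1H-inden-1-yl]acetate | CCOC(=O)C[C@H]1CC[C@H]2[C@](C)(C3OCCO3)CC=C[C@]12C
F3 | step 13 | (2E)-4-{[tert-butyl(dimethyl)silyl]oxy}-2-[(1S,3aS,7aS)-4,4,7a-trimethyloctahydro-1H-inden-1-yl]but-2-en-1-yl 2-[(4R)-2,2-dimethyl-5-oxo-1,3-dioxolan-4-yl]acetate | CC1(C)O[C@H](CC(=O)OC/C(=C/CO[Si](C)(C)C(C)(C)C)[C@H]2CC[C@H]3C(C)(C)CCC[C@]23C)C(=O)O1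
F4 | step 13 | 1-ethyl 4-[(2E)-4-{[tert-butyl(dimethyl)silyl]oxy}-2-[(1S,3aS,7aS)-4,4,7a-trimethyloctahydro-1H-inden-1-yl]but-2-en-1-yl] (2R)-2-hydroxybutanedioate | CCOC(=O)[C@H](O)CC(=O)OC/C(=C/CO[Si](C)(C)C(C)(C)C)[C@H]1CC[C@H]2C(C)(C)CCC[C@]12C
F5 | step 13 | (2S,3R)-3-({[tert-butyl(dimethyl)silyl]oxy}methyl)-2-[(1R)-2-ethoxy-1-hydroxy-2-oxoethyl]-4-[(1R,3aS,7aS)-4,4,7a-trimethyloctahydro-1H-inden-1-yl]pent-4-enoic acid | C=C([C@H]1CC[C@H]2C(C)(C)CCC[C@]12C)[C@H](CO[Si](C)(C)C(C)(C)C)[C@H](C(=O)O)[C@@H](O)C(=O)OCC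
F6 | step 4 | butanedial | O=CCCC=O
F7 | step 4 | (2E,6E)-2,7-dimethylocta-2,6-dienedial | O=C/C(C)=C/CC/C=C(C)/C=O
F8 | step 4 | (2E,6E,8S)-8-hydroxy-2,7-dimethyl-10-(trimethylsilyl)deca-2,6-dien-9-ynal | O=C/C(C)=C/CC/C=C(C)/[C@H](O)C#C[Si](C)(C)C
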